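The route rests on cutting ring C away from ring A at O1–C8a and C4–C4a. Ring A, with oxygen at C5 next to C4a and hydrogen at C8 next to C8a, is the adduct of a 3-alkoxyaryne whose strained bond is C8a–C4a. In the key step this aryne, released from a phloroglucinol-derived silyl triflate that already carries the C6 geranyl group, is attacked at C8a by the alkoxide of an enantiopure β-hydroxy morpholine amide; the aryl anion at C4a is then acylated intramolecularly by the amide. Both bonds and ring C form in one operation, and the C2 stereocentre, set earlier by transfer hydrogenation, is untouched. Acid removes the four methoxymethyl groups.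

Key step: step 11

Remark: geranyl denotes (2E)-3,7-dimethylocta-2,6-dien-1-yl and MOM denotes methoxymethyl; compounds 1, 4, 15 and 17 are taken as purchased.

Step 1
Reactants: 1 phloroglucinol
Product: 2 3,5-bis(methoxymethoxy)phenol
Conditions: MOMCl (2.0 equiv), i-Pr2NEt, DMF/CH2Cl2, 0 °C to rt; chromatography
Reagents that add atoms: chloromethyl methyl ether (MOMCl), COCCl
Why: Williamson-type O-alkylation with two equivalents of MOMCl should give the bis-ether as the main fraction beside separable mono- and tris-ethers, the mono-ether being recycled.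

Step 2
Reactants: 2 3,5-bis(methoxymethoxy)phenol
Product: 3 [3,5-bis(methoxymethoxy)phenoxy]tri(propan-2-yl)silane
Conditions: TIPSCl, imidazole, DMF, rt
Reagents that add atoms: chlorotri(propan-2-yl)silane (TIPSCl), CC(C)[Si](Cl)(C(C)C)C(C)C
Why: Standard silylation of the remaining phenol installs a bulky, poorly coordinating silyl ether that shields its two ortho positions from lithiation in the next step.

Step 3
Reactants: 3 [3,5-bis(methoxymethoxy)phenoxy]tri(propan-2-yl)silane, 4 geranyl bromide
Product: 6 [4-geranyl-3,5-bis(methoxymethoxy)phenoxy]tri(propan-2-yl)silane, via aryllithium 5 (not isolated)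
Conditions: n-BuLi, THF, 0 °C; then CuI (10 mol %), 4, −78 °C to rt
Reagents that add atoms: none
Why: Directed ortho-metalation takes place at the one C–H flanked by two coordinating MOM ethers, and copper-catalysed allylic substitution of the primary bromide at its unhindered α-carbon should give the linear geranyl arene with the E alkene intact.

Step 4
Reactants: 6 [4-geranyl-3,5-bis(methoxymethoxy)phenoxy]tri(propan-2-yl)silane
Product: 7 4-geranyl-3,5-bis(methoxymethoxy)phenol
Conditions: TBAF, THF, 0 °C; aq NH4Cl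
Reagents that add atoms: none
Why: Fluoride-mediated cleavage of the aryl silyl ether frees the phenol without touching MOM ethers or alkenes.

Step 5
Reactants: 7 4-geranyl-3,5-bis(methoxymethoxy)phenol
Product: 8 4-geranyl-3,5-bis(methoxymethoxy)phenyl N-(propan-2-yl)carbamate
Conditions: i-PrNCO, Et3N (cat.), CH2Cl2, rt
Reagents that add atoms: isopropyl isocyanate, CC(C)N=C=O
Why: Amine-catalysed addition of the phenol to the isocyanate gives the secondary carbamate that serves as a removable directing group.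

Step 6
Reactants: 8 4-geranyl-3,5-bis(methoxymethoxy)phenyl N-(propan-2-yl)carbamate
Product: 12 4-geranyl-3,5-bis(methoxymethoxy)-2-(trimethylsilyl)phenyl N-(propan-2-yl)carbamate, via N-silyl carbamate 9 (not isolated), via aryllithium 10 (not isolated), via bis-silyl carbamate 11 (not isolated)
Conditions: TMSOTf, TMEDA, Et2O, 0 °C to rt; n-BuLi, TMEDA, −78 °C; TMSCl, −78 °C to rt; aq NH4Cl
Reagents that add atoms: chlorotrimethylsilane (TMSCl), C[Si](C)(C)Cl
Why: In situ N-silylation makes the carbamate a strong directing group, so directed ortho-metalation (reinforced by the adjacent MOM ether; the two ortho sites are equivalent) and C-silylation follow, and the N–Si bond is hydrolysed on work-up.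

Step 7
Reactants: 12 4-geranyl-3,5-bis(methoxymethoxy)-2-(trimethylsilyl)phenyl N-(propan-2-yl)carbamate
Product: 14 4-geranyl-3,5-bis(methoxymethoxy)-2-(trimethylsilyl)phenyl trifluoromethanesulfonate, via silyl phenol 13 (not isolated)
Conditions: DBU, Et2NH, MeCN, 40 °C; then PhNTf2, rt
Reagents that add atoms: N-phenylbis(trifluoromethanesulfonimide) (PhNTf2), O=S(=O)(N(c1ccccc1)S(=O)(=O)C(F)(F)F)C(F)(F)F
Why: Base-induced E1cB cleavage of the secondary carbamate (isocyanate trapped by Et2NH as a urea) liberates the phenoxide, which is sulfonylated by PhNTf2 in the same flask to the ortho-silylaryl triflate.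

Step 8
Reactants: 15 methyl 3,4-dihydroxybenzoate
Product: 16 methyl 3,4-bis(methoxymethoxy)benzoate
Conditions: MOMCl, i-Pr2NEt, CH2Cl2, 0 °C to rt
Reagents that add atoms: chloromethyl methyl ether (MOMCl), COCCl
Why: Williamson-type O-alkylation of both catechol hydroxyls, the methyl ester being inert.

Step 9
Reactants: 16 methyl 3,4-bis(methoxymethoxy)benzoate, 17 N-acetylmorpholine
Product: 19 1-[3,4-bis(methoxymethoxy)phenyl]-3-(morpholin-4-yl)propane-1,3-dione, via lithium enolate 18 (not isolated)
Conditions: LiN(i-Pr)2 (LDA, 2.2 equiv), 17 (2.2 equiv), THF, −78 °C; then 16, −78 to 0 °C; aq NH4Cl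
Reagents that add atoms: none
Why: Crossed Claisen condensation of the amide enolate with the non-enolisable aryl ester, driven by deprotonation of the β-keto amide by the second equivalent of enolate.

Step 10
Reactants: 19 1-[3,4-bis(methoxymethoxy)phenyl]-3-(morpholin-4-yl)propane-1,3-dione
Product: 20 (3S)-3-[3,4-bis(methoxymethoxy)phenyl]-3-hydroxy-1-(morpholin-4-yl)propan-1-one
Conditions: RuCl[(S,S)-TsDPEN](p-cymene) (1 mol %), HCO2H/Et3N (5:2), DMF, 30 °C
Reagents that add atoms: none
Why: Noyori–Ikariya asymmetric transfer hydrogenation of the aryl ketone, in which the (S,S)-ligand directs hydride to the Re face through the aryl/η6-arene CH–π contact of the six-membered transition state and so sets the S carbinol centre.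

Step 11
Reactants: 20 (3S)-3-[3,4-bis(methoxymethoxy)phenyl]-3-hydroxy-1-(morpholin-4-yl)propan-1-one, 14 4-geranyl-3,5-bis(methoxymethoxy)-2-(trimethylsilyl)phenyl trifluoromethanesulfonate
Product: 24 (2S)-2-[3,4-bis(methoxymethoxy)phenyl]-6-geranyl-5,7-bis(methoxymethoxy)chroman-4-one, via sodium alkoxide 21 (not isolated), via aryne 22 (not isolated), via hemiaminal 23 (not isolated)
Conditions: 20, NaH (1.05 equiv), THF, 0 °C; then 14 (1.5 equiv), KF, 18-crown-6, THF, 0 °C to rt; then AcOH, H2O, 0 °C
Reagents that add atoms: none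
Why: Proposed new method: fluoride unmasks aryne 22 from 14, the pre-formed alkoxide 21 adds through oxygen to the aryne carbon remote from the C3 methoxymethoxy group (the future C8a, leaving the inductively stabilised aryl anion at the future C4a), and this anion is captured by the morpholine amide carbonyl to give a tetrahedral hemiaminal alkoxide that releases the C4 ketone only on the acetic acid quench. The closest known reaction types are the fluoride-mediated annulation of arynes with methyl salicylates to xanthones and the formal insertion of arynes into the C–O bond of carboxylic acids; new here are an aliphatic secondary alkoxide as the oxygen nucleophile and a tertiary amide as the acyl trap. Ring C closes by a 6-exo-trig acyl capture, so that O1–C8a and C4–C4a are made in one operation as a formal [4+2] annulation. No stereocentre is created: C2 comes from 20, its C–O bond is never broken, and the S configuration is retained. The regioselectivity needed is secured by the polarisation of the 3-alkoxyaryne (distal attack, as for 3-methoxybenzyne), which also fixes the geranyl group at C6, and acyl capture is favoured over protonation by the proton-free medium. The persistent hemiaminal keeps the base-labile flavanone (retro-oxa-Michael racemisation) masked until the neutral work-up, and an amide in place of an ester disfavours retro-aldol cleavage and acyl transfer of 21.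

Step 12
Reactants: 24 (2S)-2-[3,4-bis(methoxymethoxy)phenyl]-6-geranyl-5,7-bis(methoxymethoxy)chroman-4-one
Product: 25 nymphaeol A
Conditions: HCl (3 M aq)/MeOH, 40 °C, argon
Reagents that add atoms: none
Why: Acid-catalysed transacetalisation with methanol removes the four MOM ethers as dimethoxymethane, and the C2 centre, which is not enolisable, should keep its configuration under these mild acidic conditions.

Compound list

1 | phloroglucinol (benzene-1,3,5-triol) | Oc1cc(O)cc(O)c1 | starting material
2 | 3,5-bis(methoxymethoxy)phenol | COCOc1cc(O)cc(OCOC)c1 | intermediate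
3 | [3,5-bis(methoxymethoxy)phenoxy]tri(propan-2-yl)silane | COCOc1cc(OCOC)cc(O[Si](C(C)C)(C(C)C)C(C)C)c1 | intermediate
4 | geranyl bromide, (2E)-1-bromo-3,7-dimethylocta-2,6-diene | CC(C)=CCC/C(C)=C/CBr | starting material
5 | {2,6-bis(methoxymethoxy)-4-[tri(propan-2-yl)silyloxy]phenyl}lithium | COCOc1cc(O[Si](C(C)C)(C(C)C)C(C)C)cc(OCOC)c1[Li] | intermediate
6 | [4-geranyl-3,5-bis(methoxymethoxy)phenoxy]tri(propan-2-yl)silane | COCOc1cc(O[Si](C(C)C)(C(C)C)C(C)C)cc(OCOC)c1C/C=C(\C)CCC=C(C)C | intermediate
7 | 4-geranyl-3,5-bis(methoxymethoxy)phenol | COCOc1cc(O)cc(OCOC)c1C/C=C(\C)CCC=C(C)C | intermediate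
8 | 4-geranyl-3,5-bis(methoxymethoxy)phenyl N-(propan-2-yl)carbamate | CC(C)NC(=O)Oc1cc(OCOC)c(C/C=C(\C)CCC=C(C)C)c(OCOC)c1 | intermediate
9 | 4-geranyl-3,5-bis(methoxymethoxy)phenyl N-(propan-2-yl)-N-(trimethylsilyl)carbamate | CC(C)N([Si](C)(C)C)C(=O)Oc1cc(OCOC)c(C/C=C(\C)CCC=C(C)C)c(OCOC)c1 | intermediate
10 | 2-lithio derivative of 9 (lithium between the carbamate oxygen and a MOM ether) | CC(C)N([Si](C)(C)C)C(=O)Oc1cc(OCOC)c(C/C=C(\C)CCC=C(C)C)c(OCOC)c1[Li] | intermediate
11 | 4-geranyl-3,5-bis(methoxymethoxy)-2-(trimethylsilyl)phenyl N-(propan-2-yl)-N-(trimethylsilyl)carbamate | CC(C)N([Si](C)(C)C)C(=O)Oc1cc(OCOC)c(C/C=C(\C)CCC=C(C)C)c(OCOC)c1[Si](C)(C)C | intermediate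
12 | 4-geranyl-3,5-bis(methoxymethoxy)-2-(trimethylsilyl)phenyl N-(propan-2-yl)carbamate | CC(C)NC(=O)Oc1cc(OCOC)c(C/C=C(\C)CCC=C(C)C)c(OCOC)c1[Si](C)(C)C | intermediate
13 | 4-geranyl-3,5-bis(methoxymethoxy)-2-(trimethylsilyl)phenol | Oc1cc(OCOC)c(C/C=C(\C)CCC=C(C)C)c(OCOC)c1[Si](C)(C)C | intermediate
14 | 4-geranyl-3,5-bis(methoxymethoxy)-2-(trimethylsilyl)phenyl trifluoromethanesulfonate | O=S(=O)(Oc1cc(OCOC)c(C/C=C(\C)CCC=C(C)C)c(OCOC)c1[Si](C)(C)C)C(F)(F)F | intermediate
15 | methyl 3,4-dihydroxybenzoate | COC(=O)c1ccc(O)c(O)c1 | starting material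
16 | methyl 3,4-bis(methoxymethoxy)benzoate | COC(=O)c1ccc(OCOC)c(OCOC)c1 | intermediate
17 | N-acetylmorpholine, 1-(morpholin-4-yl)ethan-1-one | CC(=O)N1CCOCC1 | starting material
18 | lithium 1-(morpholin-4-yl)ethen-1-olate | C=C(O[Li])N1CCOCC1 | intermediate
19 | 1-[3,4-bis(methoxymethoxy)phenyl]-3-(morpholin-4-yl)propane-1,3-dione | O=C(CC(=O)N1CCOCC1)c1ccc(OCOC)c(OCOC)c1 | intermediate
20 | (3S)-3-[3,4-bis(methoxymethoxy)phenyl]-3-hydroxy-1-(morpholin-4-yl)propan-1-one | O=C(C[C@H](O)c1ccc(OCOC)c(OCOC)c1)N1CCOCC1 | intermediate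
21 | sodium (1S)-1-[3,4-bis(methoxymethoxy)phenyl]-3-(morpholin-4-yl)-3-oxopropan-1-olate | O=C(C[C@H]([O-])c1ccc(OCOC)c(OCOC)c1)N1CCOCC1.[Na+] | intermediate
22 | 4-geranyl-3,5-bis(methoxymethoxy)benzyne (1,2-didehydrobenzene, numbered from the strained bond) | COCOC1=CC#CC(OCOC)=C1C/C=C(\C)CCC=C(C)C | intermediate
23 | (2S)-2-[3,4-bis(methoxymethoxy)phenyl]-6-geranyl-5,7-bis(methoxymethoxy)-4-(morpholin-4-yl)chroman-4-ol (C4 epimers) | CC(C)=CCC/C(C)=C/Cc1c(OCOC)cc2c(c1OCOC)C(O)(N1CCOCC1)C[C@@H](c1ccc(OCOC)c(OCOC)c1)O2 | intermediate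
24 | (2S)-2-[3,4-bis(methoxymethoxy)phenyl]-6-geranyl-5,7-bis(methoxymethoxy)chroman-4-one | CC(C)=CCC/C(C)=C/Cc1c(OCOC)cc2c(c1OCOC)C(=O)C[C@@H](c1ccc(OCOC)c(OCOC)c1)O2 | intermediate
25 | nymphaeol A, (2S)-2-(3,4-dihydroxyphenyl)-6-geranyl-5,7-dihydroxychroman-4-one | CC(C)=CCC/C(C)=C/Cc1c(O)cc2c(c1O)C(=O)C[C@@H](c1ccc(O)c(O)c1)O2 | target

Total step count: 12. Longest linear sequence: 9 steps (steps 1–7, 11, 12); the side branch (steps 8–10) has 3 steps.

Steps most likely to fail

1. Step 11 (key step). What may go wrong: the aryl anion is protonated before it reaches the amide, so that an open aryl ether forms instead of ring C. The alkoxide may also undergo retro-aldol cleavage, or the aryne may be consumed by other nucleophiles. Fallback with known chemistry, setting out from 14 and coming back at 24: caffeic acid is alkylated with MOMCl/i-Pr2NEt to methoxymethyl (2E)-3-[3,4-bis(methoxymethoxy)phenyl]prop-2-enoate F1, and the ester is saponified (LiOH, THF/H2O) to (2E)-3-[3,4-bis(methoxymethoxy)phenyl]prop-2-enoic acid F2. With 14 and CsF in THF at 125 °C, F2 should undergo the known formal insertion of an aryne into the C–O bond of a carboxylic acid (carboxylate addition at the same distal aryne carbon, then acyl transfer to the aryl anion). This gives the 2'-hydroxychalcone (2E)-1-[3-geranyl-6-hydroxy-2,4-bis(methoxymethoxy)phenyl]-3-[3,4-bis(methoxymethoxy)phenyl]prop-2-en-1-one F3. F3 closes by oxa-Michael addition in the same flask (completed with NaOAc in EtOH if needed) to racemic 2-[3,4-bis(methoxymethoxy)phenyl]-6-geranyl-5,7-bis(methoxymethoxy)chroman-4-one F4. Preparative HPLC on a chiral stationary phase then gives 24.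

2. Step 6. What may go wrong: lateral deprotonation of the doubly activated benzylic–allylic CH2 of the geranyl chain competes with ortho-lithiation, leading to silylation or isomerisation of the side chain, or TMSOTf attacks a MOM ether. Fallback, setting out from 2 and coming back at 14: silicon is introduced before the geranyl chain, so that no organolithium base meets that CH2 group. 2 and i-PrNCO/Et3N give 3,5-bis(methoxymethoxy)phenyl N-(propan-2-yl)carbamate F5. The one-flask sequence of step 6 then runs through 3,5-bis(methoxymethoxy)phenyl N-(propan-2-yl)-N-(trimethylsilyl)carbamate F6, its 2-lithio derivative F7 and 3,5-bis(methoxymethoxy)-2-(trimethylsilyl)phenyl N-(propan-2-yl)-N-(trimethylsilyl)carbamate F8 to 3,5-bis(methoxymethoxy)-2-(trimethylsilyl)phenyl N-(propan-2-yl)carbamate F9. In F7 the site between carbamate and MOM ether should be preferred over the site between the two MOM ethers. DBU/Et2NH frees 3,5-bis(methoxymethoxy)-2-(trimethylsilyl)phenol F10, and TIPSCl/imidazole gives [3,5-bis(methoxymethoxy)-2-(trimethylsilyl)phenoxy]tri(propan-2-yl)silane F11. n-BuLi lithiates the remaining C–H between the two MOM ethers to {2,6-bis(methoxymethoxy)-3-(trimethylsilyl)-4-[tri(propan-2-yl)silyloxy]phenyl}lithium F12, and CuI-catalysed coupling with 4 gives [4-geranyl-3,5-bis(methoxymethoxy)-2-(trimethylsilyl)phenoxy]tri(propan-2-yl)silane F13. TBAF then gives phenol 13, isolated in this variant, and PhNTf2/DBU converts it into 14.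

3. Step 12. What may go wrong: protic acid induces cyclisation of the geranyl chain onto the ortho phenols, addition of methanol to the alkenes, or ring opening with loss of configuration at C2. Fallback, setting out from 24 and coming back at 25: the acetals are exchanged without protic acid. TMSOTf/2,2'-bipyridyl in MeCN (0 °C to rt) should convert the four aryl MOM ethers by silyl transfer into (2S)-2-[3,4-bis(trimethylsilyloxy)phenyl]-6-geranyl-5,7-bis(trimethylsilyloxy)chroman-4-one F14. Addition of water then hydrolyses the aryl silyl ethers to 25.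

Further compounds

F1 | step 11 | methoxymethyl (2E)-3-[3,4-bis(methoxymethoxy)phenyl]prop-2-enoate | COCOC(=O)/C=C/c1ccc(OCOC)c(OCOC)c1
F2 | step 11 | (2E)-3-[3,4-bis(methoxymethoxy)phenyl]prop-2-enoic acid | OC(=O)/C=C/c1ccc(OCOC)c(OCOC)c1
F3 | step 11 | (2E)-1-[3-geranyl-6-hydroxy-2,4-bis(methoxymethoxy)phenyl]-3-[3,4-bis(methoxymethoxy)phenyl]prop-2-en-1-one | CC(C)=CCC/C(C)=C/Cc1c(OCOC)cc(O)c(C(=O)/C=C/c2ccc(OCOC)c(OCOC)c2)c1OCOC
F4 | step 11 | racemic 2-[3,4-bis(methoxymethoxy)phenyl]-6-geranyl-5,7-bis(methoxymethoxy)chroman-4-one | CC(C)=CCC/C(C)=C/Cc1c(OCOC)cc2c(c1OCOC)C(=O)CC(c1ccc(OCOC)c(OCOC)c1)O2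
F5 | step 6 | 3,5-bis(methoxymethoxy)phenyl N-(propan-2-yl)carbamate | CC(C)NC(=O)Oc1cc(OCOC)cc(OCOC)c1
F6 | step 6 | 3,5-bis(methoxymethoxy)phenyl N-(propan-2-yl)-N-(trimethylsilyl)carbamate | CC(C)N([Si](C)(C)C)C(=O)Oc1cc(OCOC)cc(OCOC)c1
F7 | step 6 | 2-lithio derivative of F6 | CC(C)N([Si](C)(C)C)C(=O)Oc1cc(OCOC)cc(OCOC)c1[Li]
F8 | step 6 | 3,5-bis(methoxymethoxy)-2-(trimethylsilyl)phenyl N-(propan-2-yl)-N-(trimethylsilyl)carbamate | CC(C)N([Si](C)(C)C)C(=O)Oc1cc(OCOC)cc(OCOC)c1[Si](C)(C)C
F9 | step 6 | 3,5-bis(methoxymethoxy)-2-(trimethylsilyl)phenyl N-(propan-2-yl)carbamate | CC(C)NC(=O)Oc1cc(OCOC)cc(OCOC)c1[Si](C)(C)C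
F10 | step 6 | 3,5-bis(methoxymethoxy)-2-(trimethylsilyl)phenol | Oc1cc(OCOC)cc(OCOC)c1[Si](C)(C)C
F11 | step 6 | [3,5-bis(methoxymethoxy)-2-(trimethylsilyl)phenoxy]tri(propan-2-yl)silane | COCOc1cc(OCOC)c([Si](C)(C)C)c(O[Si](C(C)C)(C(C)C)C(C)C)c1
F12 | step 6 | {2,6-bis(methoxymethoxy)-3-(trimethylsilyl)-4-[tri(propan-2-yl)silyloxy]phenyl}lithium | COCOc1cc(O[Si](C(C)C)(C(C)C)C(C)C)c([Si](C)(C)C)c(OCOC)c1[Li]
F13 | step 6 | [4-geranyl-3,5-bis(methoxymethoxy)-2-(trimethylsilyl)phenoxy]tri(propan-2-yl)silane | COCOc1cc(O[Si](C(C)C)(C(C)C)C(C)C)c([Si](C)(C)C)c(OCOC)c1C/C=C(\C)CCC=C(C)C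
F14 | step 12 | (2S)-2-[3,4-bis(trimethylsilyloxy)phenyl]-6-geranyl-5,7-bis(trimethylsilyloxy)chroman-4-one | CC(C)=CCC/C(C)=C/Cc1c(O[Si](C)(C)C)cc2c(c1O[Si](C)(C)C)C(=O)C[C@@H](c1ccc(O[Si](C)(C)C)c(O[Si](C)(C)C)c1)O2
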